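I gave each flask 6.0 min at one temperature and followed the chain length, with G the monomer, D the monomer in chains, and Z the living ends.

| flask | G | J | E | time |
|---|---|---|---|---|
| north-west | 0.15 M | 2 mol% | 0.35 mM | 6.0 min |
| south-west | 0.15 M | 2 mol% | 0.80 mM | 6.0 min |

    J + E → J.E (k1 = 1280 L mol⁻¹ s⁻¹)
    D + Z → G + Z, rate k2*[Z] as long as [D] is above zero (k2 = 0.0375 s⁻¹)
    G + J → Z + D (k3 = 1.27 L mol⁻¹ s⁻¹)
    G → X (k4 = 2.77 × 10⁻⁵ s⁻¹)
    G + Z → D + Z, rate k5*[Z]*[G] (k5 = 0.577 L mol⁻¹ s⁻¹)

- which of the two ends with the longer chains by the average number of monomer units in a chain (chains begun, living or dead) ("neither" if they lie within 10%) (north-west / south-west / neither)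
- average number of monomer units in a chain (chains begun, living or dead) at the end, north-west
- average number of monomer units in a chain (chains begun, living or dead) at the end, south-west

- the average divides the monomer in chains by the number of chains begun, living and dead together
- run time (north-west): 6.0 min

- I carried a zero for the scale, the floor c* = 0.0650 M: the G concentration at which growth and unzipping cancel, 0.0375 s⁻¹ over 0.577 L mol⁻¹ s⁻¹, the equilibrium monomer concentration. Net growth goes with the excess of G over c*.
- On the first rung, E fell by half in 0.181 s with J at its charge, faster than J reacted with G at its charge, which took a half-life of 3.64 s. So I took the chains begun as charged J less E: 2.65 mM north-west, 2.20 mM south-west.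
- On the next rung, with Z steady (pseudo-first-order), G relaxes towards c* over a time τ = 1/(growth constant × Z): 10.9 min north-west, 13.1 min south-west. Both are longer than the run, so I expected each flask to be caught on the way, with a share f = 1 − exp(−t/τ) of the excess turned to D: 42.3% and 36.7%.
- On the slowest rung, G goes to X with a half-life of 7.0 h, far longer than either τ, so I dropped it.
- My length was the excess of charged G over c*, times f, over Z: 13.6 north-west and 14.2 south-west. South-west has fewer chains but a smaller share, so I answered neither.
- The forecast said neither, with 13.9 (13 to 14.8) north-west and 14.5 (13.6 to 15.4) south-west, a little above mine, holding that “its fewer chains and lower conversion nearly cancel”.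
- The flasks gave 13.9 north-west and 14.5 south-west, so the answer was neither: the two lengths lay within 10%, with Z at 0.00265 M north-west and 0.00220 M south-west.
- At 6.00 min south-west still held G at 1.80 times c*, with D made 1.80 times as fast as it was undone. Unzipping was part of what kept chains short, the short run the other part: north-west's 13.9 became 24.2 without unzipping, and 29.4 when left until 60.0 min. The neighbour charged with 0.38 M of G, 0.80 mM of E and J at the same loading began 6.80 mM of chains, so my rule gave 35.0, and that flask ended at 35.0.

All constants belong to no real substance; the run is a simulation.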